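## The problem

The target is a tricycle. A 2-acetoxy-3,4-dihydro-2H-pyran (ring A: O, C2, C1, C5, C4, C3) is cis-fused through C1–C5 to a cycloheptenone (ring B: C1, C10, C9, C8, C7, C6, C5), and ring B carries a cis-fused gem-dimethylcyclopropane (ring C: C6, C7, C11). Five stereocentres must be set: C1 and C5 (cis fusion), C6 and C7 (cyclopropane on the face of ring B opposite C4, H5 and H6 trans), and the acetal carbon C2 (H2 cis to H1, acetate on the side of C10). C1/C5 are the anchor: the convex face of the cis-fused bicycle can direct C6, C6 can direct C7, and the same face can steer a hydride to C2. C10 is sp2 in the target, so any centre placed there earlier is a spectator. Almost every group is fragile: the anomeric acetate sits on an enol-ether oxygen, the C15 acetate is allylic to that enol ether, C8/C14 form a 4-oxo-2-enal, and C1–H is vinylogously acidic. The aldehyde, the C9=C10 alkene and the acetates must therefore appear late and without acid or strong base. The feature that opens the key step is the acylcyclopropane: the C8 carbonyl is bonded to cyclopropane carbon C7, whose neighbour C6 is a ring-B atom and whose partner C11 carries two methyl groups. This is the product pattern of a 1,2-acyl shift in a β,γ-unsaturated ketone. Cutting C7–C8 and C6–C11 and re-joining C8 to C6 contracts ring B to a cyclohexanone with a 2-methylprop-1-enyl group on C6.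

## Retrosynthesis

**32 back to 28 (C–O and oxidation-level changes only).** The C15 acetate is traced to TBDPS ether 30 through alcohol 31, and the C14 aldehyde to allylic alcohol 29 and its TBS ether 28. Two different silyl ethers are preferred to an acetal at C14, because an acetal could only be opened with acid, which the anomeric acetate and the enol ether would not survive. The cost is two extra deprotections. The forward steps must tell a primary TBS ether from a primary TBDPS ether and leave the acetal acetate alone.

**28 back to 24.** The C9=C10 bond is removed as a Saegusa disconnection to silyl enol ether 27. The acetal acetate goes back to lactone 25 through aluminium hemiacetal 26, and 25 to ketone 24. Reducing the lactone while the ketone is hidden as its enol ether avoids reducing and re-oxidising an enone. Trapping the hemiacetal as the acetate avoids a free lactol whose open form is an enol. Ketone 24 can enolise only towards C9, because C7 is a cyclopropane carbon. The reduction must deliver hydride to C2 from the face of H1.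

**24 back to 23 (key disconnection).** C7–C8 and C6–C11 are cut and C8 is re-joined to C6. This removes the seven-membered ring, the cyclopropane and two stereocentres at once and leaves 23, a cis-fused cyclohexanone with a 2-methylprop-1-enyl group on C6 cis to C4. The neighbouring cuts (acylation at C8–C9, or carbene addition across C6–C7) each make one ring and need the seven-membered ring from elsewhere. The forward reaction, a sensitised 1,2-acyl shift, must work on a freely rotating alkene and pass the C6 configuration on to C7.

**23 back to 19.** The C6 centre is taken back to dienolate 22 of the epimer mixture 21 (kinetic protonation). Ring A is opened at the enol-ester O–C3 bond to a δ-formyl acid, stored as acid acetal 19, with hydroxy lactone 20 on the way. A 2-pyranone used as dienophile would be the shortest source of ring A, but its 3,4-bond is a reluctant 2π partner and electron-rich dienes are likely to attack its 6-position instead. Closing ring A after ring B avoids that. The forward step must dehydrate a formyl acid without base strong enough to move the β,γ-alkene into conjugation.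

**19 back to 15.** The imide is restored (17, with peroxy acid 18 in the forward sense) and C6–C7 is cut to silyl enol ether 15 and bromide 16. The cut is placed on the enol silane because a free cyclohexanone could enolise towards C9 as easily as towards C6, whereas 15 holds the double bond between C8 and C6 by construction. The coupling must consume the enol silane without equilibration.

**15 back to 8 and 14.** The six-membered ring is cut at C9–C10 and C1–C5 (Diels–Alder). This pairing, not the one cutting C1–C10 and C5–C6, puts the enol silane on the C6 side. The chelated imide on C1 sends C9 to C10, and the endo rule sets the C5 side chain cis to C2. The auxiliary fixes the absolute configuration at C1. The (E)-dienophile places the C10 substituent trans to C2; this is accepted because C10 becomes sp2 in step 16.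

**Fragments.** Diene 8 is the enol silane of enone 7, which comes from aldehyde 6 and ylide 5, then monosilyl ether 4, diol 3 and malonates 2 and 1. The side chain thus carries C3 as an acetal and C15 as a silyl ether from the start, so two hydroxymethyl groups never need to be told apart later. Imide 14 is cut at the N–acyl bond to acid 11 (through mixed anhydride 13) and auxiliary 12. Acid 11 is cut at its double bond (cross-metathesis) to acrylic acid 9 and allyl ether 10.

## Roads not taken

**Alternative 1:** The cut is C8–C9, made when ring A and the cyclopropane already exist. In the forward step (Me3Si)3SiH and an initiator would turn a C8 selenoester into an acyl radical that closes 7-endo onto the methylene carbon C9 of a thioacrylate on C1. The product is keto thioester A1, with both acetates in place.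
- Merits: the conditions are neutral and tin-free, and the acetal acetate and enol ether should tolerate them. Acyl-radical additions to acrylate-type acceptors are established, and the polarity match favours attack at the terminal carbon over 6-exo closure at C10. The key step is better precedented than the one chosen here, and no late reduction of a lactone is needed.
- Weak points: the step forms one bond and no stereocentre of the target. C1, C2, C5, C6 and C7 would have to be assembled beforehand on a monocyclic dihydropyran with no carbocycle to relay stereochemistry. A seven-membered radical closure is slow enough for reduction or decarbonylation of the acyl radical to compete. The thioester-to-aldehyde change and the C9=C10 dehydrogenation would fall on a substrate that already carries every labile group.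
- Comparison: the chosen plan makes two rings, two bonds and two stereocentres in its key step and sets C1/C5 by a cycloaddition. Against the better precedent of Alternative 1 it can only offer a conventional fallback for its photochemical step.

**Alternative 2:** The cut is the ring-fusion bond C1–C5. The forward step is a divinylcyclopropane–cycloheptadiene rearrangement on warming to room temperature, which breaks C7–C9 of a cyclopropane (C9, C8, C7) and forms C1–C5, giving cycloheptadiene A2.
- Merits: the reaction is pericyclic and stereospecific, gives the cis C1/C5 relationship reliably, and relays the chirality of an easily made cyclopropane. As a ring-forming step it is clearly more certain than the photochemical shift.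
- Weak points: A2 is far from the target. It has no oxygen at C8, no gem-dimethylcyclopropane and no ring A. Its two alkenes (C6=C7 and C9=C10) must be told apart for a face-selective isopropylidene transfer, the doubly allylic C8 must be oxidised, and the dioxane on C5 must be opened with its two CH2O arms differentiated and oxidised to build C3 and C15.
- Comparison: the chosen plan delivers the cyclopropane and the C8 ketone in the key step and leaves only oxidation-level adjustments. It trades the reliability of Alternative 2 for a much shorter endgame.

**Alternative 3:** The cut is C4–C5 and O–C2, so ring A is built last. An imidazol-2-ylidene catalyst would join the bicyclic α,β-unsaturated acyl fluoride A3 with enol silane A4 by Michael addition and lactonisation to give enol lactone enone A5.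
- Merits: the annulation is convergent and established for dihydropyranones. It makes ring A in its lactone oxidation state in one step from a simple aldehyde derivative, with C9=C10 already present. Addition at C5 anti to the cyclopropane is the required sense.
- Weak points: the hard part, an enantiopure bicyclo[5.1.0] dienone A3 with both cyclopropane centres, is left to an earlier unspecified stage. The acyl azolium is cross-conjugated with competing electrophilic carbons. C1 of A5 is set by protonation and is vinylogously acidic. The lactone must later be reduced beside an enone.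
- Comparison: Alternative 3 makes ring A in one step, where the chosen route spends steps 1–5, 10 and 11 on it; that is a real advantage. The chosen plan sets against it that its key step solves the ring B/cyclopropane problem, and that the ketone is still saturated when the lactone is reduced, so it can be masked as an enol ether.

Key step: step 13

Remark on the chemistry: atom numbers C1–C15 are those of the target throughout; the side-chain carbon C4 is racemic in 4–20 (it becomes sp2 in 21) and C6 is unassigned in 17–21 (it is set in step 12).

Step 1
Reactants: 1 diethyl 2-(ethoxymethylene)malonate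
Product: 2 diethyl 2-(diethoxymethyl)malonate
Conditions: EtOH, NaOEt (5 mol%), rt
Reagents that add atoms: ethanol, CCO
Why: Conjugate (oxa-Michael) addition of ethoxide to the doubly activated alkene and protonation of the malonate anion should give the acetal, which stores C3 at the aldehyde level; no stereocentre is formed.

Step 2
Reactants: 2 diethyl 2-(diethoxymethyl)malonate
Product: 3 2-(diethoxymethyl)propane-1,3-diol
Conditions: LiAlH4, THF, 0 °C → rt
Reagents that add atoms: none
Why: LiAlH4 reduction of both esters; the acetal is inert to hydride.

Step 3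
Reactants: 3 2-(diethoxymethyl)propane-1,3-diol
Product: 4 racemic 3-[(tert-butyldiphenylsilyl)oxy]-2-(diethoxymethyl)propan-1-ol
Conditions: TBDPSCl (0.9 equiv), imidazole, THF, 0 °C (excess diol recovered)
Reagents that add atoms: tert-butyl(chloro)diphenylsilane, CC(C)(C)[Si](Cl)(c1ccccc1)c1ccccc1
Why: Monosilylation of a symmetric diol with a substoichiometric silyl chloride; the new centre (C4) is racemic, which is harmless because C4 becomes sp2 in 21.

Step 4
Reactants: 4 racemic 3-[(tert-butyldiphenylsilyl)oxy]-2-(diethoxymethyl)propan-1-ol; 5 1-(triphenyl-λ5-phosphanylidene)propan-2-one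
Product: 7 racemic (E)-5-{[(tert-butyldiphenylsilyl)oxy]methyl}-6,6-diethoxyhex-3-en-2-one, via aldehyde 6 (not isolated)
Conditions: Dess–Martin periodinane, pyridine, CH2Cl2, 0 °C → rt; then 5, 40 °C
Reagents that add atoms: none
Why: Dess–Martin oxidation followed in the same flask by Wittig olefination with a stabilised ylide should give the (E)-enone and spares the β-silyloxy aldehyde an isolation.

Step 5
Reactants: 7 racemic (E)-5-{[(tert-butyldiphenylsilyl)oxy]methyl}-6,6-diethoxyhex-3-en-2-one
Product: 8 racemic (E)-5-{[(tert-butyldiphenylsilyl)oxy]methyl}-6,6-diethoxy-2-[(triethylsilyl)oxy]hexa-1,3-diene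
Conditions: Et3SiCl, LiN(SiMe3)2, THF, −78 °C
Reagents that add atoms: chlorotriethylsilane, CC[Si](Cl)(CC)CC
Why: Kinetic deprotonation of the methyl ketone gives the cross-conjugated enolate, which is silylated on oxygen (enol silane formation); an amide base is used so that no silyl triflate can ionise the acetal.

Step 6
Reactants: 9 acrylic acid; 10 allyloxy(tert-butyl)dimethylsilane
Product: 11 (E)-4-[(tert-butyldimethylsilyl)oxy]but-2-enoic acid
Conditions: second-generation Grubbs catalyst (2 mol%), CH2Cl2, 40 °C
Reagents that add atoms: none
Why: Olefin cross-metathesis between an electron-poor acrylate partner and an allyl ether is selective for the cross product and for the (E)-alkene.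

Step 7
Reactants: 11 (E)-4-[(tert-butyldimethylsilyl)oxy]but-2-enoic acid; 12 (R)-4-benzyl-1,3-oxazolidin-2-one
Product: 14 (R)-4-benzyl-3-{(E)-4-[(tert-butyldimethylsilyl)oxy]but-2-enoyl}-1,3-oxazolidin-2-one, via mixed pivalic anhydride 13 (not isolated)
Conditions: t-BuCOCl, Et3N, THF, −20 °C; then LiCl, 12, rt
Reagents that add atoms: none
Why: N-Acylation of the oxazolidinone through the mixed pivalic anhydride; the hindered pivaloyl carbonyl directs attack to the enoyl carbonyl.

Step 8
Reactants: 8 racemic (E)-5-{[(tert-butyldiphenylsilyl)oxy]methyl}-6,6-diethoxy-2-[(triethylsilyl)oxy]hexa-1,3-diene; 14 (R)-4-benzyl-3-{(E)-4-[(tert-butyldimethylsilyl)oxy]but-2-enoyl}-1,3-oxazolidin-2-one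
Product: 15 cyclohexene adduct (imide on C1; CH2OTBS on C10 trans to C2; C8=C6 triethylsilyl enol ether; C5 side chain cis to C2; both C4 epimers)
Conditions: Me2AlCl (1.4 equiv), CH2Cl2, −78 °C
Reagents that add atoms: none
Why: Auxiliary-controlled, Lewis-acid-promoted Diels–Alder reaction: the chelated s-cis imide is attacked on the face away from the benzyl group, which sets C1; the nucleophilic diene terminus C9 bonds to C10 (β to the imide); endo approach puts the C5 side chain cis to C2. The (E)-dienophile leaves the C10 substituent trans to C2 as a spectator centre.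

Step 9
Reactants: 15 cyclohexene adduct; 16 1-bromo-2-methylprop-1-ene
Product: 17 cyclohexanone imide with the 2-methylprop-1-enyl group on C6 (C6 and C4 epimers)
Conditions: Pd(OAc)2 (5 mol%), P(t-Bu)3 (10 mol%), Bu3SnF (1.2 equiv), CsF (1.4 equiv), toluene, 85 °C
Reagents that add atoms: none
Why: Pd-catalysed α-alkenylation of a ketone enolate, run through the tin enolate released in situ from the enol silane so that the C6–C7 bond forms only at the carbon fixed by the cycloaddition; the C6 configuration is not controlled here and is set in step 12.

Step 10
Reactants: 17 cyclohexanone imide with the 2-methylprop-1-enyl group on C6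
Product: 19 cyclohexanone carboxylic acid (C2 acid on C1), via peroxy acid 18 (not isolated)
Conditions: LiOH, H2O2, THF–H2O, 0 °C; Na2SO3; 1 M HCl
Reagents that add atoms: hydrogen peroxide, OO
Why: Hydroperoxide cleavage of the N-acyl oxazolidinone at the exocyclic carbonyl, with sulfite reduction of the peroxy acid; the mild, cold conditions should leave C1 and the β,γ-alkene untouched, and the auxiliary is recovered.

Step 11
Reactants: 19 cyclohexanone carboxylic acid
Product: 21 cis-fused enol lactone ketone (ring A closed; both C6 epimers), via hydroxy lactone 20 (not isolated)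
Conditions: PPTS, acetone–H2O, 45 °C; then DCC, DMAP (cat.), CH2Cl2, 0 °C → rt
Reagents that add atoms: water, O
Why: Acetal hydrolysis gives the δ-formyl acid (held as its hydroxy lactone); carbodiimide activation and O-acylation of the aldehyde enol then close the enol δ-lactone (enol lactonisation). This removes the C4 stereocentre, and PPTS spares both silyl ethers.

Step 12
Reactants: 21 cis-fused enol lactone ketone (both C6 epimers)
Product: 23 key precursor: cis-fused enol lactone ketone carrying the 2-methylprop-1-enyl group on C6 cis to C4, via potassium dienolate 22 (not isolated)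
Conditions: KN(SiMe3)2 (1.05 equiv), THF, −78 °C; then AcOH, −78 °C
Reagents that add atoms: none
Why: Deprotonation at the doubly activated C6–H gives the dienolate, and kinetic α-protonation from the convex face (that of H1 and H5) should give the β,γ-unsaturated ketone with the alkenyl group cis to C4. In this C10 series that epimer also has the alkenyl group equatorial, so it is not lost on standing.

Step 13
Reactants: 23 key precursor
Product: 24 tricyclic enol lactone ketone (seven-membered ring B fused to the gem-dimethylcyclopropane; C9–C10 saturated)
Conditions: hν (300 nm, Pyrex), acetone (solvent and sensitiser), degassed, rt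
Reagents that add atoms: none
Why: Proposed new method: triplet energy transfer from acetone to the β,γ-unsaturated ketone should bond the carbonyl carbon C8 to C7 (three-membered closure to a diradical with a tertiary centre at C11), cleave C8–C6 so that the carbonyl re-forms inside a seven-membered ring, and close the C6/C11 1,3-diradical to the cyclopropane. The closest known reaction type is the sensitised oxa-di-π-methane rearrangement of rigid β,γ-unsaturated ketones, which has not been used to enlarge a ring through an exocyclic, freely rotating alkene. Ring B arises by net insertion of C7 between C8 and C6 (1,2-acyl shift), ring C by radical recombination. C7 is set by the alkene face that C8 reaches: with the alkenyl group cis to C4 and the C6–H bond eclipsing the isopropylidene unit (allylic strain), C11 should end on the face opposite C4. C6 follows because the cyclopropane can only be cis-fused to the seven-membered ring. The step needs the triplet 1,2-shift to beat the singlet 1,3-acyl shift and decay by alkene twisting; sensitisation bypasses the singlet state, and the tertiary C11 radical and the ring-held carbonyl favour bonding. The reaction must proceed from the chair in which the alkenyl group is axial.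

Step 14
Reactants: 24 tricyclic enol lactone ketone
Product: 25 C8 tert-butyldimethylsilyl enol ether (C8=C9) of 24
Conditions: TBSOTf, Et3N, CH2Cl2, −78 → 0 °C
Reagents that add atoms: tert-butyldimethylsilyl trifluoromethanesulfonate, CC(C)(C)[Si](C)(C)OS(=O)(=O)C(F)(F)F
Why: Soft enolisation and O-silylation; only C9 can enolise because a double bond to cyclopropane carbon C7 is strongly disfavoured. The enol silane masks the ketone against hydride and prepares the later dehydrogenation.

Step 15
Reactants: 25 C8 tert-butyldimethylsilyl enol ether of 24
Product: 27 C2 acetal acetate (H2 cis to H1), via aluminium hemiacetal 26 (not isolated)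
Conditions: i-Bu2AlH, CH2Cl2, −78 °C; then pyridine, DMAP, Ac2O, −78 → −20 °C
Reagents that add atoms: acetic anhydride, CC(=O)OC(C)=O
Why: Reductive acetylation: semi-reduction of the enol lactone and acetylation of the aluminium hemiacetal at low temperature avoids a free lactol. Hydride should add to C2 from the convex face, anti to C10, so that H2 ends cis to H1 and the acetate on the side of C10, as in the target.

Step 16
Reactants: 27 C2 acetal acetate
Product: 28 enone (C8 ketone, C9=C10, CH2OTBS on C10)
Conditions: Pd(OAc)2 (1.1 equiv), MeCN, rt
Reagents that add atoms: none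
Why: Saegusa oxidation: palladation at C9 and β-hydride elimination of H10 give the conjugated enone and erase the spectator centre C10. Stoichiometric Pd(OAc)2 without phosphine keeps soluble reduced palladium, which could ionise the anomeric acetate, to a minimum.

Step 17
Reactants: 28 enone
Product: 29 C14 allylic alcohol
Conditions: HF·pyridine, pyridine, THF, 0 °C
Reagents that add atoms: none
Why: Buffered fluoride desilylation; the primary TBS ether is cleaved far faster than the TBDPS ether, and the buffered medium should leave the acetal acetate and enol ether intact.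

Step 18
Reactants: 29 C14 allylic alcohol
Product: 30 keto-enal (C14 aldehyde; C15 still OTBDPS)
Conditions: MnO2, CH2Cl2, rt
Reagents that add atoms: none
Why: MnO2 oxidation of the allylic alcohol to the enal under neutral, heterogeneous conditions.

Step 19
Reactants: 30 keto-enal
Product: 32 target diacetate, via C15 alcohol 31 (not isolated)
Conditions: HF·pyridine, pyridine, THF, rt; then Ac2O, DMAP, 0 °C
Reagents that add atoms: acetic anhydride, CC(=O)OC(C)=O
Why: Fluoride desilylation of the TBDPS ether and acetylation in the same flask, so that the free C15 alcohol is not left beside the acetal acetate; no stereocentre is touched.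

Compound list

1 | diethyl 2-(ethoxymethylene)malonate | CCOC=C(C(=O)OCC)C(=O)OCC | starting material
2 | diethyl 2-(diethoxymethyl)malonate | CCOC(OCC)C(C(=O)OCC)C(=O)OCC | intermediate
3 | 2-(diethoxymethyl)propane-1,3-diol | CCOC(OCC)C(CO)CO | intermediate
4 | racemic 3-[(tert-butyldiphenylsilyl)oxy]-2-(diethoxymethyl)propan-1-ol | CCOC(OCC)C(CO)CO[Si](c1ccccc1)(c1ccccc1)C(C)(C)C | intermediate
5 | 1-(triphenyl-λ5-phosphanylidene)propan-2-one | CC(=O)C=P(c1ccccc1)(c1ccccc1)c1ccccc1 | starting material
6 | racemic 3-[(tert-butyldiphenylsilyl)oxy]-2-(diethoxymethyl)propanal | CCOC(OCC)C(C=O)CO[Si](c1ccccc1)(c1ccccc1)C(C)(C)C | intermediate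
7 | racemic (E)-5-{[(tert-butyldiphenylsilyl)oxy]methyl}-6,6-diethoxyhex-3-en-2-one | CC(=O)/C=C/C(CO[Si](c1ccccc1)(c1ccccc1)C(C)(C)C)C(OCC)OCC | intermediate
8 | racemic (E)-5-{[(tert-butyldiphenylsilyl)oxy]methyl}-6,6-diethoxy-2-[(triethylsilyl)oxy]hexa-1,3-diene | C=C(O[Si](CC)(CC)CC)/C=C/C(CO[Si](c1ccccc1)(c1ccccc1)C(C)(C)C)C(OCC)OCC | intermediate
9 | acrylic acid | C=CC(=O)O | starting material
10 | allyloxy(tert-butyl)dimethylsilane | C=CCO[Si](C)(C)C(C)(C)C | starting material
11 | (E)-4-[(tert-butyldimethylsilyl)oxy]but-2-enoic acid | CC(C)(C)[Si](C)(C)OC/C=C/C(=O)O | intermediate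
12 | (R)-4-benzyl-1,3-oxazolidin-2-one | O=C1N[C@H](Cc2ccccc2)CO1 | starting material
13 | mixed anhydride of 11 with pivalic acid | CC(C)(C)[Si](C)(C)OC/C=C/C(=O)OC(=O)C(C)(C)C | intermediate
14 | (R)-4-benzyl-3-{(E)-4-[(tert-butyldimethylsilyl)oxy]but-2-enoyl}-1,3-oxazolidin-2-one | CC(C)(C)[Si](C)(C)OC/C=C/C(=O)N1[C@H](Cc2ccccc2)COC1=O | intermediate
15 | Diels–Alder adduct: N-acyl (R)-4-benzyloxazolidinone of a cyclohex-3-ene-1-carboxylic acid; ring carbons C1 (acyl C2), C10 (CH2OTBS, trans to C2), C9, C8 (OSiEt3, C8=C6), C6, C5 (side chain CH(CH2OTBDPS)CH(OEt)2, cis to C2); both epimers at side-chain carbon C4 | O=C(N1[C@H](Cc2ccccc2)COC1=O)[C@H]3[C@H](CO[Si](C)(C)C(C)(C)C)CC(O[Si](CC)(CC)CC)=C[C@H]3C(CO[Si](c4ccccc4)(c4ccccc4)C(C)(C)C)C(OCC)OCC | intermediate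
16 | 1-bromo-2-methylprop-1-ene | CC(C)=CBr | starting material
17 | as 15, but C8 ketone and 2-methylprop-1-enyl on C6 (both C6 epimers, both C4 epimers) | O=C(N1[C@H](Cc2ccccc2)COC1=O)[C@H]3[C@H](CO[Si](C)(C)C(C)(C)C)CC(=O)C(C=C(C)C)[C@H]3C(CO[Si](c4ccccc4)(c4ccccc4)C(C)(C)C)C(OCC)OCC | intermediate
18 | peroxy acid from 17 (C2 = C(=O)OOH) | OOC(=O)[C@H]1[C@H](CO[Si](C)(C)C(C)(C)C)CC(=O)C(C=C(C)C)[C@H]1C(CO[Si](c2ccccc2)(c2ccccc2)C(C)(C)C)C(OCC)OCC | intermediate
19 | carboxylic acid from 17 (C2 = CO2H on C1; C10 CH2OTBS trans, C5 side chain cis to C2) | OC(=O)[C@H]1[C@H](CO[Si](C)(C)C(C)(C)C)CC(=O)C(C=C(C)C)[C@H]1C(CO[Si](c2ccccc2)(c2ccccc2)C(C)(C)C)C(OCC)OCC | intermediate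
20 | hydroxy lactone: 6-hydroxytetrahydropyran-2-one ring A (O–C2(=O)–C1–C5–C4–C3(OH)) cis-fused to the cyclohexanone; C3, C4 and C6 unassigned | OC1OC(=O)[C@H]2[C@H](CO[Si](C)(C)C(C)(C)C)CC(=O)C(C=C(C)C)[C@H]2C1CO[Si](c3ccccc3)(c3ccccc3)C(C)(C)C | intermediate
21 | cis-fused enol lactone ketone: ring A O–C2(=O)–C1–C5–C4(CH2OTBDPS)=C3; cyclohexanone with CH2OTBS on C10 (trans to C2) and 2-methylprop-1-enyl on C6 (both epimers) | CC(C)(C)[Si](c1ccccc1)(c1ccccc1)OCC1=COC(=O)[C@H]2[C@H](CO[Si](C)(C)C(C)(C)C)CC(=O)C(C=C(C)C)[C@@H]12 | intermediate
22 | potassium dienolate of 21 (C8–O–K, C8=C6) | CC(C)(C)[Si](c1ccccc1)(c1ccccc1)OCC1=COC(=O)[C@H]2[C@H](CO[Si](C)(C)C(C)(C)C)CC([O-])=C(C=C(C)C)[C@@H]12.[K+] | intermediate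
23 | key precursor: 21 with the 2-methylprop-1-enyl group on C6 cis to C4 (H5 and H6 cis) | CC(C)(C)[Si](c1ccccc1)(c1ccccc1)OCC1=COC(=O)[C@H]2[C@H](CO[Si](C)(C)C(C)(C)C)CC(=O)[C@@H](C=C(C)C)[C@@H]12 | intermediate
24 | tricyclic enol lactone ketone: ring B seven-membered (C1, C10, C9, C8, C7, C6, C5), gem-dimethylcyclopropane C6–C7–C11 cis-fused on the face opposite C4 (H5/H6 trans, H6/H7 cis), CH2OTBS on C10 | CC(C)(C)[Si](c1ccccc1)(c1ccccc1)OCC1=COC(=O)[C@H]2[C@H](CO[Si](C)(C)C(C)(C)C)CC(=O)[C@H]3[C@@H]([C@@H]12)C3(C)C | intermediate
25 | C8 tert-butyldimethylsilyl enol ether of 24 (C8=C9) | CC(C)(C)[Si](c1ccccc1)(c1ccccc1)OCC1=COC(=O)[C@H]2[C@H](CO[Si](C)(C)C(C)(C)C)C=C(O[Si](C)(C)C(C)(C)C)[C@H]3[C@@H]([C@@H]12)C3(C)C | intermediate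
26 | diisobutylaluminium hemiacetal at C2 of 25 (O–Al on the side of C10) | CC(C)(C)[Si](c1ccccc1)(c1ccccc1)OCC1=CO[C@@H](O[Al](CC(C)C)CC(C)C)[C@H]2[C@H](CO[Si](C)(C)C(C)(C)C)C=C(O[Si](C)(C)C(C)(C)C)[C@H]3[C@@H]([C@@H]12)C3(C)C | intermediate
27 | C2 acetal acetate (H2 cis to H1, acetate on the side of C10); C8 silyl enol ether retained | CC(C)(C)[Si](c1ccccc1)(c1ccccc1)OCC1=CO[C@@H](OC(C)=O)[C@H]2[C@H](CO[Si](C)(C)C(C)(C)C)C=C(O[Si](C)(C)C(C)(C)C)[C@H]3[C@@H]([C@@H]12)C3(C)C | intermediate
28 | enone: C8 ketone, C9=C10, CH2OTBS on C10, C15 OTBDPS, C2 acetate | CC(C)(C)[Si](c1ccccc1)(c1ccccc1)OCC1=CO[C@@H](OC(C)=O)[C@H]2C(CO[Si](C)(C)C(C)(C)C)=CC(=O)[C@H]3[C@@H]([C@@H]12)C3(C)C | intermediate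
29 | C14 allylic alcohol of 28 | CC(C)(C)[Si](c1ccccc1)(c1ccccc1)OCC1=CO[C@@H](OC(C)=O)[C@H]2C(CO)=CC(=O)[C@H]3[C@@H]([C@@H]12)C3(C)C | intermediate
30 | keto-enal: C14 aldehyde on C10, C8 ketone, C15 OTBDPS, C2 acetate | CC(C)(C)[Si](c1ccccc1)(c1ccccc1)OCC1=CO[C@@H](OC(C)=O)[C@H]2C(C=O)=CC(=O)[C@H]3[C@@H]([C@@H]12)C3(C)C | intermediate
31 | C15 alcohol of 30 | OCC1=CO[C@@H](OC(C)=O)[C@H]2C(C=O)=CC(=O)[C@H]3[C@@H]([C@@H]12)C3(C)C | intermediate
32 | target: C2 acetate (H2 cis to H1), C15 acetate, C14 aldehyde on C10, C9=C10, C8 ketone, cis ring fusion at C1/C5, gem-dimethylcyclopropane C6–C7–C11 on the face opposite C4 | CC(=O)OCC1=CO[C@@H](OC(C)=O)[C@H]2C(C=O)=CC(=O)[C@H]3[C@@H]([C@@H]12)C3(C)C | target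

Total step count: 19. Longest linear sequence: 17 steps (steps 1–5 and 8–19); the dienophile branch (steps 6 and 7) joins at step 8.

Steps least certain to work

Step 13 (key step, proposed new method). The most likely failure is loss of the triplet energy by twisting of the free alkene, together with α-cleavage at C8–C6 leading to the 1,3-acyl-shift isomer or to scrambling of C6. The risk is raised because the chair with the alkenyl group axial, the only one with the needed overlap, should be the minor conformer when the C10 substituent is trans to C2. Photoaddition of acetone to the enol-ether alkene is a further drain. Fallback with known chemistry, setting out from 15 and returning at 24: Simmons–Smith cyclopropanation (Et2Zn, CH2I2) of the enol silane should give the triethylsilyloxy-cyclopropane F1. FeCl3 in DMF opens its internal bond with ring expansion to the β-chloro cycloheptanone F2, and NaOAc in MeOH eliminates HCl to the cyclohept-2-enone F3. Isopropylidene transfer from diphenylsulfonium isopropylide (sulfur-ylide cyclopropanation), adding to C6 anti to the C5 side chain, gives the gem-dimethylcyclopropyl ketone F4. LiOH/H2O2 then gives the peroxy acid F5 and, after sulfite, the carboxylic acid F6. PPTS in wet acetone gives the hydroxy lactone F7, and DCC/DMAP closes ring A to 24.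

Step 9. Slow silicon-to-tin exchange, equilibration of the enolate towards C9, or base-induced migration of the new alkene into conjugation would erode the regiochemical advantage of the enol silane. Fallback, setting out from 15 and returning at 17: allylation of the enol silane with 2-methylallyl methyl carbonate under Pd(PPh3)4 catalysis (Tsuji–Trost type) should give the α-(2-methylallyl) ketone F8. RhCl3·3H2O in EtOH then moves the 1,1-disubstituted alkene by one position to the trisubstituted 2-methylprop-1-enyl group.

Step 8. The strong Lewis acid may ionise the diethyl acetal or lead to conjugate addition without ring closure, and the branched C5 terminus may lower endo and facial selectivity.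

Step 15. The tetrahedral aluminium intermediate of an enol ester may collapse with ring opening before it is acetylated, leading to over-reduction, or hydride may arrive from the concave face.

Step 16. Reduced palladium formed during the oxidation may ionise the anomeric acetate, or the hindered silyl enol ether may react sluggishly. Fallback, setting out from 27 and returning at 28: PhSeCl converts the enol silane into the C9 phenylselanyl ketone F9. H2O2 with pyridine at 0 °C then triggers selenoxide syn-elimination towards H10.

Step 12. Protonation at C11 instead of C6, or from the concave face, would give the conjugated isomer or the wrong C6 epimer. Fallback, setting out from 21 and returning at 23: equilibration with DBU in CH2Cl2 relies on thermodynamic instead of kinetic control, since the wanted epimer has the alkenyl group equatorial; the minor epimer is separated and recycled. No new compound is involved.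

Further compounds

F1 | step 13 | triethylsilyloxy-cyclopropane from 15 (CH2 added across C8=C6) | O=C(N1[C@H](Cc2ccccc2)COC1=O)[C@H]3[C@H](CO[Si](C)(C)C(C)(C)C)CC4(O[Si](CC)(CC)CC)CC4[C@H]3C(CO[Si](c5ccccc5)(c5ccccc5)C(C)(C)C)C(OCC)OCC
F2 | step 13 | β-chloro cycloheptanone (C8 ketone, C7 methylene, Cl on C6) | O=C(N1[C@H](Cc2ccccc2)COC1=O)[C@H]3[C@H](CO[Si](C)(C)C(C)(C)C)CC(=O)CC(Cl)[C@H]3C(CO[Si](c4ccccc4)(c4ccccc4)C(C)(C)C)C(OCC)OCC
F3 | step 13 | cyclohept-2-enone (C8 ketone, C7=C6) | O=C(N1[C@H](Cc2ccccc2)COC1=O)[C@H]3[C@H](CO[Si](C)(C)C(C)(C)C)CC(=O)C=C[C@H]3C(CO[Si](c4ccccc4)(c4ccccc4)C(C)(C)C)C(OCC)OCC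
F4 | step 13 | gem-dimethylcyclopropyl ketone imide (cyclopropane C6–C7–C11 on the face opposite C4) | O=C(N1[C@H](Cc2ccccc2)COC1=O)[C@H]3[C@H](CO[Si](C)(C)C(C)(C)C)CC(=O)[C@H]5[C@@H]([C@H]3C(CO[Si](c4ccccc4)(c4ccccc4)C(C)(C)C)C(OCC)OCC)C5(C)C
F5 | step 13 | peroxy acid from F4 | OOC(=O)[C@H]3[C@H](CO[Si](C)(C)C(C)(C)C)CC(=O)[C@H]5[C@@H]([C@H]3C(CO[Si](c4ccccc4)(c4ccccc4)C(C)(C)C)C(OCC)OCC)C5(C)C
F6 | step 13 | carboxylic acid from F4 | OC(=O)[C@H]3[C@H](CO[Si](C)(C)C(C)(C)C)CC(=O)[C@H]5[C@@H]([C@H]3C(CO[Si](c4ccccc4)(c4ccccc4)C(C)(C)C)C(OCC)OCC)C5(C)C
F7 | step 13 | hydroxy lactone from F6 | OC1OC(=O)[C@H]2[C@H](CO[Si](C)(C)C(C)(C)C)CC(=O)[C@H]3[C@@H]([C@H]2C1CO[Si](c4ccccc4)(c4ccccc4)C(C)(C)C)C3(C)C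
F8 | step 9 | α-(2-methylallyl) ketone imide (2-methylallyl on C6) | O=C(N1[C@H](Cc2ccccc2)COC1=O)[C@H]3[C@H](CO[Si](C)(C)C(C)(C)C)CC(=O)C(CC(C)=C)[C@H]3C(CO[Si](c4ccccc4)(c4ccccc4)C(C)(C)C)C(OCC)OCC
F9 | step 16 | C9 phenylselanyl ketone from 27 | CC(C)(C)[Si](c1ccccc1)(c1ccccc1)OCC1=CO[C@@H](OC(C)=O)[C@H]2[C@H](CO[Si](C)(C)C(C)(C)C)C([Se]c4ccccc4)C(=O)[C@H]3[C@@H]([C@@H]12)C3(C)C
F0 | step 12 | none | none
A1 | alternative 1 | tricyclic keto thioester with both acetates (ethyl thioester on C10, C9–C10 saturated) | CC(=O)OCC1=CO[C@@H](OC(C)=O)[C@H]2[C@@H](C(=O)SCC)CC(=O)[C@H]3[C@@H]([C@@H]12)C3(C)C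
A2 | alternative 2 | cis-6,7-disubstituted cyclohepta-1,4-diene | CC(C)(C)[Si](C)(C)OC[C@H]1C(CO[Si](C)(C)C(C)(C)C)=CCC=C[C@H]1C2COC(C)(C)OC2
A3 | alternative 3 | bicyclic α,β-unsaturated acyl fluoride (C2 acyl fluoride on the C1=C5 alkene) | O=C(F)C1=C[C@@H]2[C@H](C(=O)C=C1C(OC)OC)C2(C)C
A4 | alternative 3 | trimethylsilyl enol ether of 3-(tert-butyldimethylsilyloxy)propanal | C[Si](C)(C)OC=CCO[Si](C)(C)C(C)(C)C
A5 | alternative 3 | tricyclic enol lactone enone | CC(C)(C)[Si](C)(C)OCC1=COC(=O)[C@H]2C(C(OC)OC)=CC(=O)[C@H]3[C@@H]([C@@H]12)C3(C)C
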